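## Retrosynthetic overview

1. The target comes from its octabenzyl ether by one hydrogenolysis; the side-chain carbinol (Cβ–OH) comes from a phenol-tethered syn-hydrosilylation/Tamao oxidation of an (E)-1,3-diarylpropene, directed by Cα.
2. The 2,4,6-trioxyphenyl terminus is attached by olefin cross-metathesis of a 6-C-(1-arylbut-2-enyl)catechin with 2,4,6-tris(benzyloxy)styrene.
3. Key bond C6(catechin)–Cα: aromatic Claisen [3,3] rearrangement of a catechin 5-O-[(S,Z)-4-arylbut-3-en-2-yl] ether, with 1,3-chirality transfer from the carbinol carbon.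
4. That ether comes from Mitsunobu inversion between a catechin with 5-OH as its only free phenol (from (+)-taxifolin by chelation-controlled tribenzylation and C4 deoxygenation) and an (R)-arylbutynol (Sonogashira on (R)-but-3-yn-2-ol), then Lindlar reduction.
5. Rings: none is built. The flavan ring C is bought intact with taxifolin; a six-membered oxasiline forms transiently in the hydrosilylation and is cleaved in the same flask.

Assumption: (+)-taxifolin, 4-bromo-1,2-bis(benzyloxy)benzene, (R)-but-3-yn-2-ol and 2,4,6-tris(benzyloxy)benzaldehyde are taken as commercial.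

In the text, Cα is the diaryl-substituted side-chain carbon, Cβ the carbinol carbon and Cγ the CH2 on the phloroglucinol ring.

## Route

Step 1
Reactants: 1 (+)-taxifolin
Product: 2 7,3',4'-tri-O-benzyl-(+)-taxifolin
Conditions: BnBr (3.1 equiv), K2CO3, DMF, 0 °C to rt, argon
Reagents that add atoms: benzyl bromide, BrCc1ccccc1
Why: Williamson etherification in which the 5-OH is held in a hydrogen bond to the C4 carbonyl and the 3-OH is an alcohol, so only the 7-, 3'- and 4'-phenols are alkylated, while the bought 2,3-trans stereocentres are untouched.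

Step 2
Reactants: 2 7,3',4'-tri-O-benzyl-(+)-taxifolin
Product: 4 7,3',4'-tri-O-benzyl-(+)-catechin, via aryl ethyl carbonate 3 (not isolated)
Conditions: ClCO2Et (1.1 equiv), Et3N, THF, 0 °C; then NaBH4, H2O, 0 °C to rt
Reagents that add atoms: none
Why: Reductive deoxygenation of an o-acylphenol through its carbonate: hydride reduces C4=O, the carbonate migrates to the new alkoxide and leaves to give an o-quinone methide, and a second hydride reduces it to CH2, which frees 5-OH as the only phenol and leaves C2 and C3 unchanged (3R becomes 3S by priority change only).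

Step 3
Reactants: 5 4-bromo-1,2-bis(benzyloxy)benzene; 6 (R)-but-3-yn-2-ol
Product: 7 (R)-4-[3,4-bis(benzyloxy)phenyl]but-3-yn-2-ol
Conditions: PdCl2(PPh3)2 (3 mol %), CuI (5 mol %), Et3N, THF, 65 °C
Reagents that add atoms: none
Why: Sonogashira coupling at the terminal alkyne, which does not touch the bought carbinol stereocentre.

Step 4
Reactants: 4 7,3',4'-tri-O-benzyl-(+)-catechin; 7 (R)-4-[3,4-bis(benzyloxy)phenyl]but-3-yn-2-ol
Product: 8 catechin 5-O-[(2S)-4-arylbut-3-yn-2-yl] ether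
Conditions: PPh3, DIAD, THF, 0 °C to rt
Reagents that add atoms: none
Why: Mitsunobu etherification of the only free phenol with clean SN2 inversion at the propargylic carbon (R to S); the hindered flavan 3-OH is a poor Mitsunobu substrate and stays free.

Step 5
Reactants: 8 catechin 5-O-[(2S)-4-arylbut-3-yn-2-yl] ether
Product: 9 catechin 5-O-[(2S,3Z)-4-arylbut-3-en-2-yl] ether
Conditions: H2 (1 atm), Pd/CaCO3 poisoned with Pb(OAc)2 (Lindlar catalyst), quinoline, EtOAc, rt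
Reagents that add atoms: none
Why: Lindlar syn-semihydrogenation gives the Z-alkene; benzyl ethers and the allylic C–O bond survive the poisoned catalyst and the S centre is not involved.

Step 6
Reactants: 9 catechin 5-O-[(2S,3Z)-4-arylbut-3-en-2-yl] ether
Product: 10 6-C-[(1R,2E)-1-arylbut-2-enyl]-7,3',4'-tri-O-benzyl-(+)-catechin
Conditions: PhNEt2, BHT (cat.), 185 °C, sealed tube
Reagents that add atoms: none
Why: Aromatic Claisen [3,3] rearrangement to C6, the only free ortho position; in the chair transition state the Z-aryl group is axial, which forces the methyl group equatorial, so the C–O chirality is transferred suprafacially (S at the ether carbon gives R at Cα) and the new alkene is E.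

Step 7
Reactants: 11 2,4,6-tris(benzyloxy)benzaldehyde
Product: 12 2,4,6-tris(benzyloxy)styrene
Conditions: Ph3PCH3Br, KOtBu, THF, 0 °C to rt
Reagents that add atoms: methyltriphenylphosphonium bromide, C[P+](c1ccccc1)(c1ccccc1)c1ccccc1.[Br-]
Why: Wittig methylenation of a non-enolisable aryl aldehyde.

Step 8
Reactants: 10 6-C-[(1R,2E)-1-arylbut-2-enyl]-7,3',4'-tri-O-benzyl-(+)-catechin; 12 2,4,6-tris(benzyloxy)styrene
Product: 13 6-C-[(1R,2E)-1-aryl-3-(2,4,6-tris(benzyloxy)phenyl)prop-2-enyl]-7,3',4'-tri-O-benzyl-(+)-catechin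
Conditions: RuCl2(H2IMes)(=CH-C6H4-2-OiPr) (second-generation Hoveyda–Grubbs catalyst, 10 mol %), 12 (3 equiv), 1,4-benzoquinone (20 mol %), toluene, 60 °C, argon sparge
Reagents that add atoms: none
Why: Olefin cross-metathesis exchanges the methyl-bearing alkene terminus for the styrenyl terminus with loss of propene and E selectivity; Cα is not touched and benzoquinone suppresses Ru–H alkene migration.

Step 9
Reactants: 13 6-C-[(1R,2E)-1-aryl-3-(2,4,6-tris(benzyloxy)phenyl)prop-2-enyl]-7,3',4'-tri-O-benzyl-(+)-catechin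
Product: 16 octa-O-benzyl ether of the target gambiriin, via bis(dimethylsilyl) ether 14 (not isolated), via cyclic siloxane 15 (not isolated)
Conditions: (HMe2Si)2NH, 60 °C, then evaporate; Pt2[(CH2=CHSiMe2)2O]3 (Karstedt catalyst, 0.5 mol %), toluene, 60 °C; then 30% H2O2, KF, KHCO3, THF/MeOH, rt
Reagents that add atoms: hydrogen peroxide, OO
Why: Tamao intramolecular hydrosilylation followed by Tamao–Fleming oxidation: the 5-O–SiMe2H tether adds Si–H syn by 6-exo closure, silicon going to Cβ on the alkene face that places the Cα aryl group and the new benzyl group trans and pseudo-equatorial on the oxasiline ring, and C–Si is then oxidised to C–OH with retention, so Cα (R) sets Cβ (S).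

Step 10
Reactants: 16 octa-O-benzyl ether of the target gambiriin
Product: 17 target gambiriin
Conditions: H2 (1 atm), Pd(OH)2/C, THF/MeOH 1:1, rt
Reagents that add atoms: none
Why: Global hydrogenolysis of eight benzyl ethers; the flavan C2–O1 bond, the C–C-linked diarylmethine and the homobenzylic carbinol are stable under these conditions, so no stereocentre is affected.

## Compound list

1 | (+)-taxifolin, (2R,3R)-dihydroquercetin | O=C1[C@H](O)[C@@H](c2ccc(O)c(O)c2)Oc2cc(O)cc(O)c21 | starting material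
2 | 7,3',4'-tri-O-benzyl-(+)-taxifolin, (2R,3R)-7-(benzyloxy)-2-[3,4-bis(benzyloxy)phenyl]-3,5-dihydroxychroman-4-one | O=C1[C@H](O)[C@@H](c2ccc(OCc3ccccc3)c(OCc3ccccc3)c2)Oc2cc(OCc3ccccc3)cc(O)c21 | intermediate
3 | aryl ethyl carbonate, (2R,3R)-7-(benzyloxy)-2-[3,4-bis(benzyloxy)phenyl]-3-hydroxy-4-oxochroman-5-yl ethyl carbonate | O=C1[C@H](O)[C@@H](c2ccc(OCc3ccccc3)c(OCc3ccccc3)c2)Oc2cc(OCc3ccccc3)cc(OC(=O)OCC)c21 | intermediate (not isolated)
4 | 7,3',4'-tri-O-benzyl-(+)-catechin, (2R,3S)-7-(benzyloxy)-2-[3,4-bis(benzyloxy)phenyl]chromane-3,5-diol | C1[C@H](O)[C@@H](c2ccc(OCc3ccccc3)c(OCc3ccccc3)c2)Oc2cc(OCc3ccccc3)cc(O)c21 | intermediate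
5 | 4-bromo-1,2-bis(benzyloxy)benzene | Brc1ccc(OCc2ccccc2)c(OCc2ccccc2)c1 | starting material
6 | (R)-but-3-yn-2-ol | C[C@@H](O)C#C | starting material
7 | (R)-4-[3,4-bis(benzyloxy)phenyl]but-3-yn-2-ol | C[C@@H](O)C#Cc1ccc(OCc2ccccc2)c(OCc2ccccc2)c1 | intermediate
8 | (2R,3S)-7-(benzyloxy)-2-[3,4-bis(benzyloxy)phenyl]-5-{[(2S)-4-[3,4-bis(benzyloxy)phenyl]but-3-yn-2-yl]oxy}chroman-3-ol | C[C@H](Oc1cc(OCc2ccccc2)cc2c1C[C@H](O)[C@@H](c1ccc(OCc3ccccc3)c(OCc3ccccc3)c1)O2)C#Cc1ccc(OCc2ccccc2)c(OCc2ccccc2)c1 | intermediate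
9 | (2R,3S)-7-(benzyloxy)-2-[3,4-bis(benzyloxy)phenyl]-5-{[(2S,3Z)-4-[3,4-bis(benzyloxy)phenyl]but-3-en-2-yl]oxy}chroman-3-ol | C[C@H](Oc1cc(OCc2ccccc2)cc2c1C[C@H](O)[C@@H](c1ccc(OCc3ccccc3)c(OCc3ccccc3)c1)O2)/C=C\c1ccc(OCc2ccccc2)c(OCc2ccccc2)c1 | intermediate
10 | (2R,3S)-7-(benzyloxy)-2-[3,4-bis(benzyloxy)phenyl]-6-{(1R,2E)-1-[3,4-bis(benzyloxy)phenyl]but-2-en-1-yl}chromane-3,5-diol | C/C=C/[C@H](c1ccc(OCc2ccccc2)c(OCc2ccccc2)c1)c1c(OCc2ccccc2)cc2c(c1O)C[C@H](O)[C@@H](c1ccc(OCc3ccccc3)c(OCc3ccccc3)c1)O2 | intermediate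
11 | 2,4,6-tris(benzyloxy)benzaldehyde | O=Cc1c(OCc2ccccc2)cc(OCc2ccccc2)cc1OCc1ccccc1 | starting material
12 | 2,4,6-tris(benzyloxy)styrene | C=Cc1c(OCc2ccccc2)cc(OCc2ccccc2)cc1OCc1ccccc1 | intermediate
13 | (2R,3S)-7-(benzyloxy)-2-[3,4-bis(benzyloxy)phenyl]-6-{(1R,2E)-1-[3,4-bis(benzyloxy)phenyl]-3-[2,4,6-tris(benzyloxy)phenyl]prop-2-en-1-yl}chromane-3,5-diol | O(Cc1ccccc1)c1cc(OCc2ccccc2)cc(OCc2ccccc2)c1/C=C/[C@H](c1ccc(OCc2ccccc2)c(OCc2ccccc2)c1)c1c(OCc2ccccc2)cc2c(c1O)C[C@H](O)[C@@H](c1ccc(OCc3ccccc3)c(OCc3ccccc3)c1)O2 | intermediate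
14 | 3,5-bis-O-(dimethylsilyl) ether of 13 | O(Cc1ccccc1)c1cc(OCc2ccccc2)cc(OCc2ccccc2)c1/C=C/[C@H](c1ccc(OCc2ccccc2)c(OCc2ccccc2)c1)c1c(OCc2ccccc2)cc2c(c1O[SiH](C)C)C[C@H](O[SiH](C)C)[C@@H](c1ccc(OCc3ccccc3)c(OCc3ccccc3)c1)O2 | intermediate (not isolated)
15 | cyclic siloxane: 5-O–SiMe2–Cβ six-membered oxasiline fused at C5–C6 of the chroman, carrying trans (4R)-3,4-bis(benzyloxy)phenyl and (3S)-2,4,6-tris(benzyloxy)benzyl groups, with 3-O-SiHMe2 retained | O(Cc1ccccc1)c1cc(OCc2ccccc2)cc(OCc2ccccc2)c1C[C@H]1[C@H](c2ccc(OCc3ccccc3)c(OCc3ccccc3)c2)c2c(OCc3ccccc3)cc3c(c2O[Si]1(C)C)C[C@H](O[SiH](C)C)[C@@H](c2ccc(OCc4ccccc4)c(OCc4ccccc4)c2)O3 | intermediate (not isolated)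
16 | octa-O-benzyl ether of the target gambiriin, (2R,3S)-7-(benzyloxy)-2-[3,4-bis(benzyloxy)phenyl]-6-{(1R,2S)-1-[3,4-bis(benzyloxy)phenyl]-2-hydroxy-3-[2,4,6-tris(benzyloxy)phenyl]propyl}chromane-3,5-diol | O(Cc1ccccc1)c1cc(OCc2ccccc2)cc(OCc2ccccc2)c1C[C@H](O)[C@H](c1ccc(OCc2ccccc2)c(OCc2ccccc2)c1)c1c(OCc2ccccc2)cc2c(c1O)C[C@H](O)[C@@H](c1ccc(OCc3ccccc3)c(OCc3ccccc3)c1)O2 | intermediate
17 | target gambiriin, (2R,3S)-2-(3,4-dihydroxyphenyl)-6-[(1R,2S)-1-(3,4-dihydroxyphenyl)-2-hydroxy-3-(2,4,6-trihydroxyphenyl)propyl]chromane-3,5,7-triol | Oc1cc(O)c(C[C@H](O)[C@H](c2ccc(O)c(O)c2)c2c(O)cc3c(c2O)C[C@H](O)[C@@H](c2ccc(O)c(O)c2)O3)c(O)c1 | target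

## Step count and risks

Total step count: 10. Longest linear sequence: 8 (steps 1, 2, 4, 5, 6, 8, 9, 10).

**Step 6 (Claisen rearrangement of the Z-ether).** A Z-γ-aryl allyl ether rearranges slowly because the aryl group is axial in the chair; at 185 °C ionisation of the electron-rich allyl ether, para migration through C4a, or abnormal Claisen products could erode yield or chirality transfer. The fallback sets out from 5 (with 4 as the coupling partner) and comes back at 10 through the E series. Sonogashira coupling of 5 with (S)-but-3-yn-2-ol (C[C@H](O)C#C) gives (S)-4-[3,4-bis(benzyloxy)phenyl]but-3-yn-2-ol F1. Trans-hydroalumination with NaAlH2(OCH2CH2OCH3)2 in THF gives (2S,3E)-4-[3,4-bis(benzyloxy)phenyl]but-3-en-2-ol F2. Mitsunobu coupling of F2 with 4 (inversion) gives the catechin 5-O-[(2R,3E)-4-arylbut-3-en-2-yl] ether F3. With both substituents equatorial in the chair, F3 rearranges at 140–160 °C and, because carbinol configuration and alkene geometry are both reversed, delivers the same 10.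

**Step 8 (cross-metathesis).** Both partners are hindered: an α-diaryl-branched internal alkene and a 2,6-dialkoxystyrene that can chelate ruthenium. The fallback sets out from 10 and comes back at 13 by a metathesis/cross-coupling relay. Cross-metathesis of 10 with the small partner 4,4,5,5-tetramethyl-2-vinyl-1,3,2-dioxaborolane under RuCl2(H2IMes)(=CH-C6H4-2-OiPr) gives the (E)-alkenyl pinacol boronate F4. Suzuki–Miyaura coupling of F4 (Pd(OAc)2, SPhos, K3PO4, toluene/H2O, 80 °C) with 2-bromo-1,3,5-tris(benzyloxy)benzene F5, made by NBS bromination of commercial 1,3,5-tris(benzyloxy)benzene, gives 13 without any base strong enough to touch Cα.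

**Step 9 (tethered hydrosilylation/oxidation).** Ring size (6-exo against 7-endo), competing intermolecular hydrosilylation and the level of face selectivity are not secured by close precedent. The fallback sets out from 13 and comes back at 16, replacing tether control by 1,2-induction in a ketone reduction. TBSOTf and 2,6-lutidine give the 3,5-bis-O-TBS ether F6. Hydroboration with BH3·SMe2 and direct oxidation of the borane with pyridinium chlorochromate [C5H5NH][CrO3Cl] give the Cβ ketone F7. Boron is expected at Cβ, the electron-rich β-carbon of the 2,4,6-trialkoxystyrene unit, whose benzylic carbon is screened by two ortho benzyloxy groups; this regiochemistry is the weak point of the fallback. LiBH(sec-Bu)3 in THF at −78 °C should add hydride anti to the 2,6-dioxygenated aryl group, the largest α-substituent (Felkin–Anh), to give the (1R,2S)-alcohol F8. Bu4NF then gives 16.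

Further compounds
F1 | step 6 | (S)-4-[3,4-bis(benzyloxy)phenyl]but-3-yn-2-ol | C[C@H](O)C#Cc1ccc(OCc2ccccc2)c(OCc2ccccc2)c1
F2 | step 6 | (2S,3E)-4-[3,4-bis(benzyloxy)phenyl]but-3-en-2-ol | C[C@H](O)/C=C/c1ccc(OCc2ccccc2)c(OCc2ccccc2)c1
F3 | step 6 | (2R,3S)-7-(benzyloxy)-2-[3,4-bis(benzyloxy)phenyl]-5-{[(2R,3E)-4-[3,4-bis(benzyloxy)phenyl]but-3-en-2-yl]oxy}chroman-3-ol | C[C@@H](Oc1cc(OCc2ccccc2)cc2c1C[C@H](O)[C@@H](c1ccc(OCc3ccccc3)c(OCc3ccccc3)c1)O2)/C=C/c1ccc(OCc2ccccc2)c(OCc2ccccc2)c1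
F4 | step 8 | (E)-alkenyl pinacol boronate, 6-C-[(1R,2E)-1-[3,4-bis(benzyloxy)phenyl]-3-(4,4,5,5-tetramethyl-1,3,2-dioxaborolan-2-yl)prop-2-en-1-yl]-7,3',4'-tri-O-benzyl-(+)-catechin | CC1(C)OB(OC1(C)C)/C=C/[C@H](c1ccc(OCc2ccccc2)c(OCc2ccccc2)c1)c1c(OCc2ccccc2)cc2c(c1O)C[C@H](O)[C@@H](c1ccc(OCc3ccccc3)c(OCc3ccccc3)c1)O2
F5 | step 8 | 2-bromo-1,3,5-tris(benzyloxy)benzene | Brc1c(OCc2ccccc2)cc(OCc2ccccc2)cc1OCc1ccccc1
F6 | step 9 | 3,5-bis-O-(tert-butyldimethylsilyl) ether of 13 | O(Cc1ccccc1)c1cc(OCc2ccccc2)cc(OCc2ccccc2)c1/C=C/[C@H](c1ccc(OCc2ccccc2)c(OCc2ccccc2)c1)c1c(OCc2ccccc2)cc2c(c1O[Si](C)(C)C(C)(C)C)C[C@H](O[Si](C)(C)C(C)(C)C)[C@@H](c1ccc(OCc3ccccc3)c(OCc3ccccc3)c1)O2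
F7 | step 9 | Cβ ketone, (1R)-1-[3,4-bis(benzyloxy)phenyl]-1-[3,5-bis-O-TBS-7,3',4'-tri-O-benzylcatechin-6-yl]-3-[2,4,6-tris(benzyloxy)phenyl]propan-2-one | O(Cc1ccccc1)c1cc(OCc2ccccc2)cc(OCc2ccccc2)c1CC(=O)[C@H](c1ccc(OCc2ccccc2)c(OCc2ccccc2)c1)c1c(OCc2ccccc2)cc2c(c1O[Si](C)(C)C(C)(C)C)C[C@H](O[Si](C)(C)C(C)(C)C)[C@@H](c1ccc(OCc3ccccc3)c(OCc3ccccc3)c1)O2
F8 | step 9 | 3,5-bis-O-(tert-butyldimethylsilyl) ether of 16 | O(Cc1ccccc1)c1cc(OCc2ccccc2)cc(OCc2ccccc2)c1C[C@H](O)[C@H](c1ccc(OCc2ccccc2)c(OCc2ccccc2)c1)c1c(OCc2ccccc2)cc2c(c1O[Si](C)(C)C(C)(C)C)C[C@H](O[Si](C)(C)C(C)(C)C)[C@@H](c1ccc(OCc3ccccc3)c(OCc3ccccc3)c1)O2
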